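**Strategy.** Cembrane locants are used (C1 carries the acrylic acid, C3 the acetate). The oxolane O–C8–C9–C10–C11 with its two flanking carbinols C7 and C12 is the oxidation pattern of a 7E,11E-1,5-diene. The ring is therefore not closed directly: in a 14-membered (7S,8S,11S,12S)-bis-epoxide the oxygen of the C11–C12 oxirane attacks C8 of the protonated C7–C8 oxirane, and water cuts the O–C12 bond of the resulting bicyclic oxonium ion. The three-membered ring is thus enlarged by C10–C9–C8 to the oxolane, and C7, C8, C11 and C12 are fixed in one operation. The carbocycle is assembled from (R)-lavandulol and geranyl acetate by two sulfone alkylations.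

Key step: step 16

Remark on numbering: the cembrane locants C1–C20 are also used for the open-chain precursors, in which C5 and C6 are not yet bonded (5,6-seco).
Assumption: (R)-(−)-lavandulol and the L-fructose-derived (ent-)Shi ketone are taken as purchasable.

**Step 1**
Reactants: 1 geranyl acetate
Product: 2 (2E,6E)-8-hydroxygeranyl acetate
Conditions: SeO2 (cat.), t-BuOOH, salicylic acid (cat.), CH2Cl2, rt
Reagents that add atoms: tert-butyl hydroperoxide, CC(C)(C)OO
Why: Catalytic SeO2 allylic oxidation (ene reaction, then [2,3]-sigmatropic shift) should take the E-methyl group of the electron-rich 6,7-alkene, the 2,3-alkene being switched off by the allylic acetate, and the sigmatropic step fixes the E geometry; no stereocentre is formed.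

**Step 2**
Reactants: 2 (2E,6E)-8-hydroxygeranyl acetate
Product: 3 (2E,6E)-8-bromogeranyl acetate
Conditions: CBr4, PPh3, CH2Cl2, 0 °C
Reagents that add atoms: carbon tetrabromide, BrC(Br)(Br)Br
Why: Appel bromination displaces the oxyphosphonium group of the primary allylic alcohol by SN2 at low temperature, without allylic transposition or loss of the E geometry.

**Step 3**
Reactants: 4 (R)-lavandulol
Product: 6 (R)-lavandulyl phenyl sulfone, via (R)-lavandulyl methanesulfonate 5 (not isolated)
Conditions: MsCl, Et3N, CH2Cl2, 0 °C; solvent exchange; PhSO2Na, n-Bu4NI (cat.), DMF, 80 °C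
Reagents that add atoms: methanesulfonyl chloride, CS(=O)(=O)Cl (in 5 only); sodium benzenesulfinate, [Na+].[O-]S(=O)c1ccccc1
Why: Mesylation followed by iodide-catalysed S-alkylation of benzenesulfinate at the primary carbon installs the carbanion-stabilising sulfone, and the stereocentre of lavandulol (the future C1, R) is not involved.

**Step 4**
Reactants: 6 (R)-lavandulyl phenyl sulfone; 3 (2E,6E)-8-bromogeranyl acetate
Product: 7 (1R,7E,11E)-6-acetoxy-14-(phenylsulfonyl)-5,6-secocembra-3,7,11,15-tetraene (both C14 epimers)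
Conditions: 6, n-BuLi (1.0 equiv), THF, −78 °C; then 3, −78 → −30 °C
Reagents that add atoms: none
Why: Alkylation of the α-sulfonyl carbanion at the primary allylic bromide (SN2) should form the C13–C14 bond much faster than the carbanion attacks the acetate at −78 °C; the new sulfone-bearing centre forms as a mixture and is erased in step 5.

**Step 5**
Reactants: 7 C14-sulfonyl seco-cembrane acetate
Product: 8 (1R,7E,11E)-5,6-secocembra-3,7,11,15-tetraen-6-ol
Conditions: Mg turnings (I2-activated), MeOH, 50 °C
Reagents that add atoms: none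
Why: Single-electron reductive desulfonylation with magnesium in methanol cleaves the C–S bond of the alkyl sulfone, and the magnesium methoxide formed transesterifies the acetate in the same flask, isolated alkenes being inert.

**Step 6**
Reactants: 8 seco-cembrane C6 alcohol
Product: 10 (1R,7E,11E)-6-(phenylsulfonyl)-5,6-secocembra-3,7,11,15-tetraene, via (1R,7E,11E)-6-bromo-5,6-secocembra-3,7,11,15-tetraene 9 (not isolated)
Conditions: PBr3, Et2O, −10 °C; then PhSO2Na, DMF, rt
Reagents that add atoms: phosphorus tribromide, BrP(Br)Br (in 9 only); sodium benzenesulfinate, [Na+].[O-]S(=O)c1ccccc1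
Why: SN2 bromination of the geraniol-type alcohol and S-alkylation of sulfinate at the primary allylic carbon (no SN2′ product, E retained) place the sulfone at C6, where it later serves as the ring-closing nucleophile and switches off the 7,8-alkene.

**Step 7**
Reactants: 10 C6 sulfone
Product: 11 (1R,3E,7E,11E)-6-(phenylsulfonyl)-5,6-secocembra-3,7,11,15-tetraen-5-ol
Conditions: SeO2 (cat.), t-BuOOH, CH2Cl2, 0 °C → rt
Reagents that add atoms: tert-butyl hydroperoxide, CC(C)(C)OO
Why: Catalytic SeO2 allylic oxidation should again select the E-methyl group of the terminal isopropylidene, the most electron-rich and accessible alkene (the 7,8-alkene is deactivated by the allylic sulfone, the isopropenyl group is 1,1-disubstituted), and gives the 3E allylic alcohol.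

**Step 8**
Reactants: 11 allylic alcohol
Product: 12 (1R,3R,4R,7E,11E)-3,4-epoxy-6-(phenylsulfonyl)-5,6-secocembra-7,11,15-trien-5-ol
Conditions: Ti(OiPr)4, D-(−)-diethyl tartrate, t-BuOOH, 4 Å MS, CH2Cl2, −20 °C
Reagents that add atoms: tert-butyl hydroperoxide, CC(C)(C)OO
Why: Katsuki–Sharpless asymmetric epoxidation acts only on the allylic alcohol, and D-(−)-tartrate delivers oxygen to the face that gives the (3R,4R)-oxirane (reagent control; the opposite face to the one L-(+)-tartrate uses in giving (2S,3S)-epoxygeraniol).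

**Step 9**
Reactants: 12 epoxy alcohol
Product: 13 (1R,7E,11E)-5-bromo-3,4-epoxy-6-(phenylsulfonyl)-5,6-secocembra-7,11,15-triene (oxirane as in 12)
Conditions: CBr4, PPh3, 2,6-lutidine, CH2Cl2, 0 °C
Reagents that add atoms: carbon tetrabromide, BrC(Br)(Br)Br
Why: Appel bromination under buffered conditions turns the primary hydroxyl into the leaving group for ring closure without opening the oxirane.

**Step 10**
Reactants: 13 epoxy bromide
Product: 14 (1R,3R,4R,7E,11E)-3,4-epoxy-6-(phenylsulfonyl)cembra-7,11,15-triene (both C6 epimers)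
Conditions: KHMDS (1.05 equiv), THF, −78 → −30 °C, slow addition of 13, final 2 mM
Reagents that add atoms: none
Why: Intramolecular alkylation of the allylic sulfonyl carbanion (the only acidic site) at the primary bromide under high dilution should close the 14-membered ring, the two E-trisubstituted alkenes limiting the conformational freedom as in sulfone-based macrocyclisations of polyprenyl chains; C6 forms as a mixture that is erased in step 12.

**Step 11**
Reactants: 14 macrocyclic epoxy sulfone
Product: 15 (1R,3R,4S,7E,11E)-6-(phenylsulfonyl)cembra-7,11,15-triene-3,4-diol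
Conditions: HClO4 (3 % aq., cat.), THF, 0 °C → rt
Reagents that add atoms: water, O
Why: Acid-catalysed hydrolysis of the trisubstituted oxirane takes place by attack of water at the tertiary carbon C4 with inversion (borderline SN2) while C3 keeps its oxygen, which converts the (3R,4R)-oxirane into the (3R,4S)-diol; the aqueous medium suppresses cation–olefin reactions.

**Step 12**
Reactants: 15 diol sulfone
Product: 16 (1R,3R,4S,7E,11E)-cembra-7,11,15-triene-3,4-diol
Conditions: PdCl2(dppp) (cat.), LiBHEt3 (excess), THF, 0 °C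
Reagents that add atoms: none
Why: Palladium-catalysed hydride desulfonylation runs through the π-allyl complex, and hydride is delivered to the less substituted terminus C6, so that the 7E-alkene stays in place; the excess hydride covers the two hydroxyl groups.

**Step 13**
Reactants: 16 triene diol
Product: 17 (1R,3R,4S,7E,11E)-3-acetoxycembra-7,11,15-trien-4-ol
Conditions: Ac2O, pyridine, DMAP (cat.), CH2Cl2, rt
Reagents that add atoms: acetic anhydride, CC(=O)OC(C)=O
Why: DMAP-catalysed acetylation acylates the secondary C3 hydroxyl and leaves the tertiary C4 hydroxyl free.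

**Step 14**
Reactants: 17 mono-acetate
Product: 18 (1R,3R,4S,7E,11E)-3-acetoxy-4-(triethylsilyloxy)cembra-7,11,15-triene
Conditions: TESOTf, 2,6-lutidine, CH2Cl2, −78 → 0 °C
Reagents that add atoms: triethylsilyl trifluoromethanesulfonate, CC[Si](CC)(CC)OS(=O)(=O)C(F)(F)F
Why: Silylation with the silyl triflate caps the tertiary C4 hydroxyl, which would otherwise open the C7–C8 oxirane in step 16 to a 4,7-oxolane.

**Step 15**
Reactants: 18 protected diene
Product: 19 (1R,3R,4S,7S,8S,11S,12S)-3-acetoxy-7,8:11,12-diepoxy-4-(triethylsilyloxy)cembr-15-ene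
Conditions: ent-Shi ketone (0.6 equiv), Oxone, K2CO3, n-Bu4NHSO4 (cat.), MeCN/DMM/borate–EDTA buffer (pH 10.5), 0 °C
Reagents that add atoms: Oxone (potassium peroxymonosulfate), [K+].[O-]S(=O)(=O)OO
Why: Shi epoxidation through the dioxirane of the L-fructose-derived ketone (spiro transition state, reagent control) should give the (S,S)-oxirane at each E-trisubstituted ring alkene (the D-ketone gives R,R), the 1,1-disubstituted isopropenyl group reacting much more slowly.

**Step 16 (key step)**
Reactants: 19 bis-epoxide
Product: 21 (1R,3R,4S,7S,8R,11S,12R)-3-acetoxy-8,11-epoxy-4-(triethylsilyloxy)cembr-15-ene-7,12-diol, via bicyclic epoxonium ion 20 (not isolated)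
Conditions: CSA (0.2 equiv), THF/H2O 4:1, 0 °C
Reagents that add atoms: water, O
Why: Protonation of the C7–C8 oxirane lets the oxygen of the C11–C12 oxirane attack the tertiary carbon C8 from the rear (5-exo-tet closure of the O–C8 bond, inversion at C8) to give the 1-oxoniabicyclo[3.1.0]hexane 20, whose strained three-membered ring is opened by water at the tertiary carbon C12 with inversion, so that the oxirane is enlarged to the oxolane. The closest known reaction type is the epoxonium (epoxide-opening) cascade of 1,5-diepoxides terminated by an oxygen nucleophile. C7 and C11 keep the oxygen and configuration set by the Shi epoxidation, and C8 and C12 are each inverted once by stereospecific backside attack, which gives 7S,8R,11S,12R. The step needs the oxirane oxygen to attack C8 in the 5-exo mode before water opens either oxirane and before the reverse 6-endo attack on C12 occurs; the five-membered transition state at a tertiary centre, the silyl ether on the C4 oxygen (no 4,7-oxolane) and the aqueous medium (no cation–olefin reaction of the isopropenyl group) are what should secure this.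

**Step 17**
Reactants: 21 oxolane diol
Product: 23 (1R,3R,4S,7S,8R,11S,12R)-3-acetoxy-8,11-epoxy-7,12-dihydroxy-4-(triethylsilyloxy)cembr-15(17)-en-16-al, via the 16-ol (allylic alcohol) 22 (not isolated)
Conditions: SeO2 (0.5 equiv), t-BuOOH, CH2Cl2, rt; filtration; then MnO2, CH2Cl2, rt
Reagents that add atoms: tert-butyl hydroperoxide, CC(C)(C)OO
Why: SeO2/t-BuOOH ene oxidation of the only remaining alkene hydroxylates its methyl group, and MnO2 then oxidises the resulting primary allylic alcohol, and not the secondary C7 alcohol, to the enal.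

**Step 18**
Reactants: 23 enal
Product: 24 (1R,3R,4S,7S,8R,11S,12R)-3-acetoxy-8,11-epoxy-7,12-dihydroxy-4-(triethylsilyloxy)cembr-15(17)-en-16-oic acid
Conditions: NaClO2, NaH2PO4, 2-methyl-2-butene, t-BuOH/H2O, 0 °C → rt
Reagents that add atoms: sodium chlorite, [Na+].[O-]Cl=O
Why: Pinnick oxidation converts the enal to the α-methylene acid without touching alcohols, acetate or silyl ether, 2-methyl-2-butene scavenging the hypochlorite.

**Step 19**
Reactants: 24 silyl-protected acid
Product: 25 target
Conditions: HF·pyridine, THF/pyridine, 0 °C → rt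
Reagents that add atoms: none
Why: Fluoride cleavage of the tertiary triethylsilyl ether with buffered HF·pyridine should leave the acetate, the acid and the free alcohols untouched and give the target.

**Compound list**

1 | geranyl acetate | CC(C)=CCC/C(C)=C/COC(C)=O | starting material
2 | (2E,6E)-8-hydroxygeranyl acetate | OC/C(C)=C/CC/C(C)=C/COC(C)=O | intermediate
3 | (2E,6E)-8-bromogeranyl acetate | BrC/C(C)=C/CC/C(C)=C/COC(C)=O | intermediate
4 | (R)-lavandulol, (2R)-5-methyl-2-(prop-1-en-2-yl)hex-4-en-1-ol | C=C(C)[C@@H](CC=C(C)C)CO | starting material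
5 | (R)-lavandulyl methanesulfonate | C=C(C)[C@@H](CC=C(C)C)COS(C)(=O)=O | intermediate (not isolated)
6 | (R)-lavandulyl phenyl sulfone | C=C(C)[C@@H](CC=C(C)C)CS(=O)(=O)c1ccccc1 | intermediate
7 | (1R,7E,11E)-6-acetoxy-14-(phenylsulfonyl)-5,6-secocembra-3,7,11,15-tetraene, C14 epimers | C=C(C)[C@@H](CC=C(C)C)C(S(=O)(=O)c1ccccc1)C/C(C)=C/CC/C(C)=C/COC(C)=O | intermediate
8 | (1R,7E,11E)-5,6-secocembra-3,7,11,15-tetraen-6-ol | C=C(C)[C@@H](CC=C(C)C)CC/C(C)=C/CC/C(C)=C/CO | intermediate
9 | (1R,7E,11E)-6-bromo-5,6-secocembra-3,7,11,15-tetraene | C=C(C)[C@@H](CC=C(C)C)CC/C(C)=C/CC/C(C)=C/CBr | intermediate (not isolated)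
10 | (1R,7E,11E)-6-(phenylsulfonyl)-5,6-secocembra-3,7,11,15-tetraene | C=C(C)[C@@H](CC=C(C)C)CC/C(C)=C/CC/C(C)=C/CS(=O)(=O)c1ccccc1 | intermediate
11 | (1R,3E,7E,11E)-6-(phenylsulfonyl)-5,6-secocembra-3,7,11,15-tetraen-5-ol | C=C(C)[C@@H](C/C=C(C)/CO)CC/C(C)=C/CC/C(C)=C/CS(=O)(=O)c1ccccc1 | intermediate
12 | (1R,3R,4R,7E,11E)-3,4-epoxy-6-(phenylsulfonyl)-5,6-secocembra-7,11,15-trien-5-ol | C=C(C)[C@@H](C[C@H]2O[C@]2(C)CO)CC/C(C)=C/CC/C(C)=C/CS(=O)(=O)c1ccccc1 | intermediate
13 | (1R,7E,11E)-5-bromo-3,4-epoxy-6-(phenylsulfonyl)-5,6-secocembra-7,11,15-triene, oxirane as in 12 | C=C(C)[C@@H](C[C@H]2O[C@]2(C)CBr)CC/C(C)=C/CC/C(C)=C/CS(=O)(=O)c1ccccc1 | intermediate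
14 | (1R,3R,4R,7E,11E)-3,4-epoxy-6-(phenylsulfonyl)cembra-7,11,15-triene, C6 epimers | C=C(C)[C@@H]1CC/C(C)=C/CC/C(C)=C/C(S(=O)(=O)c2ccccc2)C[C@@]3(C)O[C@@H]3C1 | intermediate
15 | (1R,3R,4S,7E,11E)-6-(phenylsulfonyl)cembra-7,11,15-triene-3,4-diol, C6 epimers | C=C(C)[C@@H]1CC/C(C)=C/CC/C(C)=C/C(S(=O)(=O)c2ccccc2)C[C@](C)(O)[C@H](O)C1 | intermediate
16 | (1R,3R,4S,7E,11E)-cembra-7,11,15-triene-3,4-diol | C=C(C)[C@@H]1CC/C(C)=C/CC/C(C)=C/CC[C@](C)(O)[C@H](O)C1 | intermediate
17 | (1R,3R,4S,7E,11E)-3-acetoxycembra-7,11,15-trien-4-ol | C=C(C)[C@@H]1CC/C(C)=C/CC/C(C)=C/CC[C@](C)(O)[C@H](OC(C)=O)C1 | intermediate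
18 | (1R,3R,4S,7E,11E)-3-acetoxy-4-(triethylsilyloxy)cembra-7,11,15-triene | C=C(C)[C@@H]1CC/C(C)=C/CC/C(C)=C/CC[C@](C)(O[Si](CC)(CC)CC)[C@H](OC(C)=O)C1 | intermediate
19 | (1R,3R,4S,7S,8S,11S,12S)-3-acetoxy-7,8:11,12-diepoxy-4-(triethylsilyloxy)cembr-15-ene | C=C(C)[C@@H]1CC[C@]2(C)O[C@H]2CC[C@]3(C)O[C@H]3CC[C@](C)(O[Si](CC)(CC)CC)[C@H](OC(C)=O)C1 | intermediate
20 | bicyclic epoxonium ion (oxonium oxygen bonded to C8, C11 and C12; C7–OH) | C=C(C)[C@@H]1CC[C@]2(C)[O+]3[C@H]2CC[C@]3(C)[C@@H](O)CC[C@](C)(O[Si](CC)(CC)CC)[C@H](OC(C)=O)C1 | intermediate (not isolated)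
21 | (1R,3R,4S,7S,8R,11S,12R)-3-acetoxy-8,11-epoxy-4-(triethylsilyloxy)cembr-15-ene-7,12-diol | C=C(C)[C@@H]1CC[C@@](C)(O)[C@@H]2CC[C@@](C)(O2)[C@@H](O)CC[C@](C)(O[Si](CC)(CC)CC)[C@H](OC(C)=O)C1 | intermediate
22 | the 16-ol of 21 (2-substituted allylic alcohol, cembr-15(17)-ene-7,12,16-triol) | C=C(CO)[C@@H]1CC[C@@](C)(O)[C@@H]2CC[C@@](C)(O2)[C@@H](O)CC[C@](C)(O[Si](CC)(CC)CC)[C@H](OC(C)=O)C1 | intermediate (not isolated)
23 | the corresponding cembr-15(17)-en-16-al | C=C(C=O)[C@@H]1CC[C@@](C)(O)[C@@H]2CC[C@@](C)(O2)[C@@H](O)CC[C@](C)(O[Si](CC)(CC)CC)[C@H](OC(C)=O)C1 | intermediate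
24 | the corresponding cembr-15(17)-en-16-oic acid, 4-O-triethylsilyl ether | C=C(C(=O)O)[C@@H]1CC[C@@](C)(O)[C@@H]2CC[C@@](C)(O2)[C@@H](O)CC[C@](C)(O[Si](CC)(CC)CC)[C@H](OC(C)=O)C1 | intermediate
25 | target, (1R,3R,4S,7S,8R,11S,12R) | C=C(C(=O)O)[C@@H]1CC[C@@](C)(O)[C@@H]2CC[C@@](C)(O2)[C@@H](O)CC[C@](C)(O)[C@H](OC(C)=O)C1 | target

**Step count and risks**

Total step count: 19. Longest linear sequence: 18 steps (geranyl acetate, steps 1, 2 and 4–19); the lavandulol branch is 17 steps.

The three steps most likely to fail:

Step 16 (key step). The process at risk is the order of events. Bulk water may open one protonated oxirane before the C11–C12 oxirane oxygen has attacked C8, or the C7–C8 oxirane oxygen may attack C12 in the 6-endo sense. Either leads to oxane or oxepane isomers or to a diastereomeric oxolane, and premature loss of the silyl group would add a competing closure by the C4 hydroxyl. The fallback sets out from 19 and comes back at 21. It replaces the hydrolytic cascade by a water-free, carboxylate-terminated ring expansion with a separate unmasking. Compound 19 would be treated with BF3·OEt2 (cat.) and chloroacetic acid in CH2Cl2 at −40 °C. Without water, the first nucleophile to reach the Lewis-acid-bound C7–C8 oxirane should be the neighbouring oxirane oxygen, and the epoxonium ion is captured at C12 by the acid to give the C12 chloroacetate of 21, F1. Thiourea/NaHCO3 in EtOH should then remove the chloroacetyl group in the presence of the C3 acetate and return 21.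

Step 10. The process at risk is the rate of ring closure. Displacement of a bromide next to an oxirane is slower than an allylic alkylation, so intermolecular alkylation (oligomers), attack of the carbanion on the oxirane, or base-induced cyclopropane formation in the γ,δ-epoxy sulfone product may take over. The fallback sets out from 12 and comes back at 15. The ring would be closed by epoxide opening instead of halide displacement: 12 is added slowly to KHMDS (2.2 equiv)/18-crown-6 in THF at high dilution. The alkoxide should undergo Payne rearrangement to the terminal (3R)-3-hydroxy-(4S)-4,5-epoxide F2 (as its alkoxide, not isolated), whose CH2 group is opened by the C6 sulfonyl carbanion. This gives diol 15 directly, because the Payne step inverts C4 just as the hydrolysis of step 11 does, and it makes steps 9–11 unnecessary.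

Step 17. The process at risk is the ene oxidation itself. A 1,1-disubstituted alkene reacts sluggishly with SeO2, and long reaction times invite acid-promoted loss of the silyl group and over-oxidation. The fallback sets out from 21 and comes back at 22. The only alkene of 21 would be epoxidised with mCPBA (NaHCO3, CH2Cl2) to the 15,16-epoxide F3 (either C15 epimer serves). This is isomerised with Cp2TiCl (from Cp2TiCl2 and Mn, THF) by homolytic opening to the tertiary radical and loss of a methyl hydrogen, which gives the allylic alcohol 22. MnO2 then gives 23 as in the route.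

**Further compounds**

F1 | step 16 | (1R,3R,4S,7S,8R,11S,12R)-3-acetoxy-12-(chloroacetoxy)-8,11-epoxy-4-(triethylsilyloxy)cembr-15-en-7-ol | C=C(C)[C@@H]1CC[C@@](C)(OC(=O)CCl)[C@@H]2CC[C@@](C)(O2)[C@@H](O)CC[C@](C)(O[Si](CC)(CC)CC)[C@H](OC(C)=O)C1
F2 | step 10 | (1R,3R,4S,7E,11E)-4,5-epoxy-6-(phenylsulfonyl)-5,6-secocembra-7,11,15-trien-3-ol (Payne isomer of 12) | C=C(C)[C@@H](C[C@@H](O)[C@]2(C)CO2)CC/C(C)=C/CC/C(C)=C/CS(=O)(=O)c1ccccc1
F3 | step 17 | 15,16-epoxide of 21 (C15 epimers) | CC1(CO1)[C@@H]2CC[C@@](C)(O)[C@@H]3CC[C@@](C)(O3)[C@@H](O)CC[C@](C)(O[Si](CC)(CC)CC)[C@H](OC(C)=O)C2
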